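The route rests on building ring A last, by benzannulation onto a finished 3-aryl-4-pyranone. Ring A (C4a, C5, C6, C7, C8, C8a) is a resorcinol-type ring whose oxygens sit 1,3 on C5 and C7 and whose C4a–C8a edge belongs to pyranone ring C; a pyranonylketene and a silyl ynol ether assemble exactly this pattern. One irradiation of a 5-aryl-4-pyranon-2-yl diazomethyl ketone with (ethynyloxy)triisopropylsilane should form C8–C8a, C5–C6, C7–C8 and C4a–C5 and give the 5-hydroxy-7-silyloxy isoflavone directly. The precursor already carries ring B in its (R) form, with the phenol as a methoxymethyl ether and the tertiary alcohol as a triethylsilyl ether.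

Key step: step 12

Remarks on the chemistry:
- The only stereocenter is C2 of the dihydrofuran ring, taken as (R) from the target SMILES (priorities O1 > CMe2OH > C3H2 > H).
- The ring-B phenol is carried as a MOM acetal: it directs both aryl lithiations (steps 2 and 6), which fixes the boron at C5, and it leaves under acid, so no hydrogenation is needed next to the chromone C2=C3 bond.
- The diazo ketone is photolysed at 365 nm, outside the pyranone absorption.
- (Ethynyloxy)triisopropylsilane is assumed not to be a catalogue compound and is made in step 11. The L-fructose-derived epoxidation ketone is bought or prepared from L-sorbose.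

Step 1
Reactants: 1 3-(benzyloxy)phenol
Product: 2 1-(benzyloxy)-3-(methoxymethoxy)benzene
Conditions: MOMCl, K2CO3, acetone, rt
Reagents that add atoms: chloromethyl methyl ether, COCCl
Why: Williamson-type O-alkylation of the phenoxide should install the MOM acetal that later directs two ortho-lithiations.

Step 2
Reactants: 2 1-(benzyloxy)-3-(methoxymethoxy)benzene; 3 1-bromo-3-methylbut-2-ene (prenyl bromide)
Product: 5 1-(benzyloxy)-3-(methoxymethoxy)-2-(3-methylbut-2-en-1-yl)benzene, via aryllithium 4 (not isolated)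
Conditions: n-BuLi, THF, 0 °C; CuI (cat.), then 3, −40 °C to rt
Reagents that add atoms: none
Why: Directed ortho-metalation should occur at the ring hydrogen flanked by both oxygens, and the copper-assisted SN2 allylation of the aryllithium with the primary allylic bromide should give the linear prenyl arene.

Step 3
Reactants: 5 1-(benzyloxy)-3-(methoxymethoxy)-2-(3-methylbut-2-en-1-yl)benzene
Product: 6 (S)-3-[2-(benzyloxy)-6-(methoxymethoxy)benzyl]-2,2-dimethyloxirane
Conditions: L-fructose-derived Shi ketone (0.3 equiv), KHSO5 (as 2KHSO5·KHSO4·K2SO4), K2CO3, Bu4NHSO4 (cat.), MeCN/CH2(OMe)2/aq. Na2B4O7 buffer, 0 °C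
Reagents that add atoms: potassium peroxymonosulfate, [K+].[O-]S(=O)(=O)OO
Why: Shi asymmetric epoxidation: the chiral dioxirane should transfer oxygen to the trisubstituted olefin through a spiro transition state, and the L-fructose-derived ketone (the enantiomer of the common catalyst, which leads to the (R) series) should make the secondary epoxide carbon (S), setting the only stereocenter by reagent control.

Step 4
Reactants: 6 (S)-3-[2-(benzyloxy)-6-(methoxymethoxy)benzyl]-2,2-dimethyloxirane
Product: 8 (R)-2-[4-(methoxymethoxy)-2,3-dihydrobenzofuran-2-yl]propan-2-ol, via epoxyphenol 7 (not isolated)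
Conditions: H2 (1 atm), Pd/C, K2CO3 (0.5 equiv), MeOH, rt to 40 °C
Reagents that add atoms: none
Why: Hydrogenolysis of the aryl benzyl ether frees the phenol, whose phenoxide should open the epoxide 5-exo-tet at the secondary carbon with inversion (base favours this over 6-endo attack at the tertiary carbon), so the (S)-epoxide becomes the (R)-dihydrobenzofuran and releases the tertiary alcohol.

Step 5
Reactants: 8 (R)-2-[4-(methoxymethoxy)-2,3-dihydrobenzofuran-2-yl]propan-2-ol
Product: 9 (R)-triethyl({2-[4-(methoxymethoxy)-2,3-dihydrobenzofuran-2-yl]propan-2-yl}oxy)silane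
Conditions: TESOTf, 2,6-lutidine, CH2Cl2, −78 to −40 °C
Reagents that add atoms: triethylsilyl trifluoromethanesulfonate, CC[Si](CC)(CC)OS(=O)(=O)C(F)(F)F
Why: Silylation of the hindered tertiary alcohol with a silyl triflate and a non-nucleophilic base; the low temperature should keep the aryl MOM acetal intact.

Step 6
Reactants: 9 (R)-triethyl({2-[4-(methoxymethoxy)-2,3-dihydrobenzofuran-2-yl]propan-2-yl}oxy)silane
Product: 11 (R)-triethyl({2-[4-(methoxymethoxy)-5-(4,4,5,5-tetramethyl-1,3,2-dioxaborolan-2-yl)-2,3-dihydrobenzofuran-2-yl]propan-2-yl}oxy)silane, via aryllithium 10 (not isolated)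
Conditions: n-BuLi, TMEDA, THF, −78 to 0 °C; then i-PrOBpin, −78 °C to rt
Reagents that add atoms: 2-isopropoxy-4,4,5,5-tetramethyl-1,3,2-dioxaborolane, CC(C)OB1OC(C)(C)C(C)(C)O1
Why: Directed ortho-metalation: the MOM acetal on C4 is a stronger director than the ring ether oxygen and C5–H is its only free ortho position, so lithiation should occur at C5 and not C7, and the borate quench gives the pinacol ester.

Step 7
Reactants: 12 kojic acid
Product: 13 6-(hydroxymethyl)-4-oxo-4H-pyran-3-yl trifluoromethanesulfonate
Conditions: PhNTf2, Et3N, DMF, 0 °C to rt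
Reagents that add atoms: N-phenylbis(trifluoromethanesulfonimide), O=S(=O)(N(c1ccccc1)S(=O)(=O)C(F)(F)F)C(F)(F)F
Why: Chemoselective O-sulfonylation: only the acidic enolic 5-hydroxyl (pKa about 8) is ionised by the amine and should react with the triflimide, while the neutral primary alcohol should not.

Step 8
Reactants: 11 the pinacol boronate; 13 6-(hydroxymethyl)-4-oxo-4H-pyran-3-yl trifluoromethanesulfonate
Product: 14 (R)-2-(hydroxymethyl)-5-{4-(methoxymethoxy)-2-[2-(triethylsilyloxy)propan-2-yl]-2,3-dihydrobenzofuran-5-yl}-4H-pyran-4-one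
Conditions: Pd(OAc)2 (5 mol%), SPhos (10 mol%), K3PO4, THF/H2O, 50 °C
Reagents that add atoms: none
Why: Suzuki–Miyaura coupling: the electron-poor pyranonyl triflate should add readily to zerovalent palladium and the biaryl phosphine tolerates the ortho-alkoxy boronate, while the free alcohol, acetal and silyl ether are inert to phosphate base.

Step 9
Reactants: 14 the hydroxymethyl pyranone
Product: 15 (R)-5-{4-(methoxymethoxy)-2-[2-(triethylsilyloxy)propan-2-yl]-2,3-dihydrobenzofuran-5-yl}-4-oxo-4H-pyran-2-carboxylic acid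
Conditions: TEMPO (0.2 equiv), PhI(OAc)2 (2.5 equiv), CH2Cl2/H2O, rt
Reagents that add atoms: water, O
Why: Oxoammonium-mediated oxidation of the primary allylic-type alcohol through the aldehyde hydrate to the acid under nearly neutral, halogen-free conditions that should spare the silyl ether, the acetal and electron-rich ring B.

Step 10
Reactants: 15 the pyranone carboxylic acid
Product: 17 (R)-2-diazo-1-(5-{4-(methoxymethoxy)-2-[2-(triethylsilyloxy)propan-2-yl]-2,3-dihydrobenzofuran-5-yl}-4-oxo-4H-pyran-2-yl)ethan-1-one, via mixed anhydride 16 (not isolated)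
Conditions: i-BuOCOCl, N-methylmorpholine, THF, −15 °C; then CH2N2 (Et2O solution), 0 °C to rt, dark
Reagents that add atoms: diazomethane, C=[N+]=[N-]
Why: Acylation of diazomethane by a mixed carbonic anhydride (first stage of an Arndt–Eistert sequence), chosen because no HCl is released that could cleave the TES ether or MOM acetal; attack should occur at the more electrophilic pyranonyl carbonyl.

Step 11
Reactants: 18 3-phenylisoxazole; 19 triisopropylsilyl trifluoromethanesulfonate
Product: 22 (ethynyloxy)triisopropylsilane, via 5-lithio-3-phenylisoxazole 20 (not isolated), via lithium ethynolate 21 (not isolated)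
Conditions: n-BuLi, THF, −78 to −40 °C; then 19, −78 to 0 °C; rapid chromatography (hexanes) or bulb-to-bulb distillation
Reagents that add atoms: none
Why: Deprotonation at C5 of a 3-arylisoxazole triggers the known fragmentation of 5-lithioisoxazoles into a nitrile and a lithium ynolate, and the bulky silyl triflate should silylate the ynolate on oxygen, as is established for triisopropylsilyl electrophiles.

Step 12
Reactants: 17 the diazo ketone; 22 (ethynyloxy)triisopropylsilane
Product: 27 (R)-5-hydroxy-3-{4-(methoxymethoxy)-2-[2-(triethylsilyloxy)propan-2-yl]-2,3-dihydrobenzofuran-5-yl}-7-(triisopropylsilyloxy)-4H-chromen-4-one, via ketene 23 (not isolated), via cyclobutenone 24 (not isolated), via dienylketene 25 (not isolated), via cyclohexadienone 26 (not isolated)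
Conditions: 22 (3 equiv), hν (365 nm LED), degassed ClCH2CH2Cl, rt; then 80 °C, dark
Reagents that add atoms: none
Why: Irradiation at 365 nm, where the diazo ketone absorbs and the 3-aryl-4-pyranone does not, should expel N2 with 1,2-shift of the pyranonyl group (Wolff rearrangement, forming C8–C8a) to give ketene 23, which combines with the electron-rich alkyne 22 in a [2+2] cycloaddition (C5–C6 and C7–C8) to cyclobutenone 24. Four-electron electrocyclic opening of 24 gives dienylketene 25, and ring A is closed by a six-electron electrocyclization of the ketene carbon onto pyranone C3 (C4a–C5), after which cyclohexadienone 26 enolises to the phenol. The closest known reaction is the Danheiser photochemical benzannulation of alkenyl and heteroaryl diazomethyl ketones with silyl ynol ethers, and the vinylogous-ester C2=C3 bond of the pyranone should close more readily than a benzene ring because little aromatic stabilisation is lost. No stereocenter is created, and the (R) centre of ring B is remote and not involved. The step needs regiocontrol in the cycloaddition, secured by the polarity of the ynol ether (ketene carbonyl carbon to the unsubstituted alkyne carbon), so that the ketene oxygen ends as the C5 hydroxyl and the silyloxy carbon as C7; the closure itself has no alternative because C3 is the only ring carbon adjacent to C2. It also needs chemoselectivity for the ketene, secured by the TES ether on the tertiary alcohol and by the hydrogen bond of the new C5 hydroxyl to C4=O, which should keep the product from being acylated.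

Step 13
Reactants: 27 the bis-silylated isoflavone
Product: 28 (R)-5,7-dihydroxy-3-[2-(2-hydroxypropan-2-yl)-4-(methoxymethoxy)-2,3-dihydrobenzofuran-5-yl]-4H-chromen-4-one
Conditions: TBAF (3 equiv), AcOH (3 equiv), THF, rt
Reagents that add atoms: none
Why: Fluoride-mediated desilylation should cleave the aryl triisopropylsilyl ether (a vinylogous silyl ester) and the tertiary TES ether, while the MOM acetal is inert to buffered fluoride.

Step 14
Reactants: 28 the MOM-protected isoflavone
Product: 29 (R)-5,7-dihydroxy-3-[4-hydroxy-2-(2-hydroxypropan-2-yl)-2,3-dihydrobenzofuran-5-yl]-4H-chromen-4-one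
Conditions: HCl (2 M), MeOH/THF, 40 °C
Reagents that add atoms: none
Why: Acid-catalysed acetal exchange with methanol should remove the aryl MOM group (and any residual silyl ether on the tertiary alcohol) without touching the tertiary alcohol, the dihydrofuran or the chromone, giving the target with its (R) centre unchanged.

Compound list
1 | 3-(benzyloxy)phenol | Oc1cccc(OCc2ccccc2)c1 | starting material
2 | 1-(benzyloxy)-3-(methoxymethoxy)benzene | COCOc1cccc(OCc2ccccc2)c1 | intermediate
3 | 1-bromo-3-methylbut-2-ene (prenyl bromide) | CC(C)=CCBr | starting material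
4 | [2-(benzyloxy)-6-(methoxymethoxy)phenyl]lithium | [Li]c1c(OCOC)cccc1OCc1ccccc1 | intermediate
5 | 1-(benzyloxy)-3-(methoxymethoxy)-2-(3-methylbut-2-en-1-yl)benzene | CC(C)=CCc1c(OCOC)cccc1OCc1ccccc1 | intermediate
6 | (S)-3-[2-(benzyloxy)-6-(methoxymethoxy)benzyl]-2,2-dimethyloxirane | CC1(C)O[C@H]1Cc1c(OCOC)cccc1OCc1ccccc1 | intermediate
7 | (S)-2-[(3,3-dimethyloxiran-2-yl)methyl]-3-(methoxymethoxy)phenol (reacts as its phenoxide) | CC1(C)O[C@H]1Cc1c(O)cccc1OCOC | intermediate
8 | (R)-2-[4-(methoxymethoxy)-2,3-dihydrobenzofuran-2-yl]propan-2-ol | CC(C)(O)[C@H]1Cc2c(cccc2OCOC)O1 | intermediate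
9 | (R)-triethyl({2-[4-(methoxymethoxy)-2,3-dihydrobenzofuran-2-yl]propan-2-yl}oxy)silane | CC(C)(O[Si](CC)(CC)CC)[C@H]1Cc2c(cccc2OCOC)O1 | intermediate
10 | 5-lithio derivative of 9 (lithium on C5, ortho to the MOM acetal) | CC(C)(O[Si](CC)(CC)CC)[C@H]1Cc2c(ccc([Li])c2OCOC)O1 | intermediate
11 | (R)-triethyl({2-[4-(methoxymethoxy)-5-(4,4,5,5-tetramethyl-1,3,2-dioxaborolan-2-yl)-2,3-dihydrobenzofuran-2-yl]propan-2-yl}oxy)silane | CC(C)(O[Si](CC)(CC)CC)[C@H]1Cc2c(ccc(B3OC(C)(C)C(C)(C)O3)c2OCOC)O1 | intermediate
12 | kojic acid, 5-hydroxy-2-(hydroxymethyl)-4H-pyran-4-one | OCc1cc(=O)c(O)co1 | starting material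
13 | 6-(hydroxymethyl)-4-oxo-4H-pyran-3-yl trifluoromethanesulfonate | OCc1cc(=O)c(OS(=O)(=O)C(F)(F)F)co1 | intermediate
14 | (R)-2-(hydroxymethyl)-5-{4-(methoxymethoxy)-2-[2-(triethylsilyloxy)propan-2-yl]-2,3-dihydrobenzofuran-5-yl}-4H-pyran-4-one | CC(C)(O[Si](CC)(CC)CC)[C@H]1Cc2c(ccc(-c3coc(CO)cc3=O)c2OCOC)O1 | intermediate
15 | (R)-5-{4-(methoxymethoxy)-2-[2-(triethylsilyloxy)propan-2-yl]-2,3-dihydrobenzofuran-5-yl}-4-oxo-4H-pyran-2-carboxylic acid | CC(C)(O[Si](CC)(CC)CC)[C@H]1Cc2c(ccc(-c3coc(C(O)=O)cc3=O)c2OCOC)O1 | intermediate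
16 | isobutyl carbonic anhydride of acid 15 | CC(C)(O[Si](CC)(CC)CC)[C@H]1Cc2c(ccc(-c3coc(C(=O)OC(=O)OCC(C)C)cc3=O)c2OCOC)O1 | intermediate
17 | (R)-2-diazo-1-(5-{4-(methoxymethoxy)-2-[2-(triethylsilyloxy)propan-2-yl]-2,3-dihydrobenzofuran-5-yl}-4-oxo-4H-pyran-2-yl)ethan-1-one | CC(C)(O[Si](CC)(CC)CC)[C@H]1Cc2c(ccc(-c3coc(C(=O)C=[N+]=[N-])cc3=O)c2OCOC)O1 | intermediate
18 | 3-phenylisoxazole | c1ccc(-c2ccon2)cc1 | starting material
19 | triisopropylsilyl trifluoromethanesulfonate | CC(C)[Si](OS(=O)(=O)C(F)(F)F)(C(C)C)C(C)C | starting material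
20 | 5-lithio-3-phenylisoxazole | [Li]c1cc(-c2ccccc2)no1 | intermediate
21 | lithium ethynolate | [Li]OC#C | intermediate
22 | (ethynyloxy)triisopropylsilane | C#CO[Si](C(C)C)(C(C)C)C(C)C | intermediate
23 | (R)-2-(5-{4-(methoxymethoxy)-2-[2-(triethylsilyloxy)propan-2-yl]-2,3-dihydrobenzofuran-5-yl}-4-oxo-4H-pyran-2-yl)ethen-1-one (pyranonylketene) | CC(C)(O[Si](CC)(CC)CC)[C@H]1Cc2c(ccc(-c3coc(C=C=O)cc3=O)c2OCOC)O1 | intermediate
24 | 4-(5-aryl-4-oxo-4H-pyran-2-yl)-3-(triisopropylsilyloxy)cyclobut-2-en-1-one, aryl as in 23; the new ring carbon is transient and unassigned | CC(C)(O[Si](CC)(CC)CC)[C@H]1Cc2c(ccc(-c3coc(C4C(=O)C=C4O[Si](C(C)C)(C(C)C)C(C)C)cc3=O)c2OCOC)O1 | intermediate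
25 | (3E)-4-(5-aryl-4-oxo-4H-pyran-2-yl)-3-(triisopropylsilyloxy)buta-1,3-dien-1-one, aryl as in 23; ketene and pyranone on the same side of the double bond | CC(C)(O[Si](CC)(CC)CC)[C@H]1Cc2c(ccc(-c3coc(/C=C(O[Si](C(C)C)(C(C)C)C(C)C)\C=C=O)cc3=O)c2OCOC)O1 | intermediate
26 | 3-aryl-7-(triisopropylsilyloxy)-4aH-chromene-4,5-dione, aryl as in 23; keto tautomer of 27, C4a transient and unassigned | CC(C)(O[Si](CC)(CC)CC)[C@H]1Cc2c(ccc(C3=COC4=CC(O[Si](C(C)C)(C(C)C)C(C)C)=CC(=O)C4C3=O)c2OCOC)O1 | intermediate
27 | (R)-5-hydroxy-3-{4-(methoxymethoxy)-2-[2-(triethylsilyloxy)propan-2-yl]-2,3-dihydrobenzofuran-5-yl}-7-(triisopropylsilyloxy)-4H-chromen-4-one | CC(C)(O[Si](CC)(CC)CC)[C@H]1Cc2c(ccc(-c3coc4cc(O[Si](C(C)C)(C(C)C)C(C)C)cc(O)c4c3=O)c2OCOC)O1 | intermediate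
28 | (R)-5,7-dihydroxy-3-[2-(2-hydroxypropan-2-yl)-4-(methoxymethoxy)-2,3-dihydrobenzofuran-5-yl]-4H-chromen-4-one | CC(C)(O)[C@H]1Cc2c(ccc(-c3coc4cc(O)cc(O)c4c3=O)c2OCOC)O1 | intermediate
29 | (R)-5,7-dihydroxy-3-[4-hydroxy-2-(2-hydroxypropan-2-yl)-2,3-dihydrobenzofuran-5-yl]-4H-chromen-4-one | CC(C)(O)[C@H]1Cc2c(ccc(-c3coc4cc(O)cc(O)c4c3=O)c2O)O1 | target

Total step count: 14.
Longest linear sequence: 12 steps (steps 1–6, 8, 9, 10, 12, 13, 14). Steps 7 and 11 are one-step side branches.

Steps most likely to fail

Step 12 (key step). What may go wrong: light may be absorbed by the pyranone or by the product instead of the diazo ketone; the excited diazo ketone may react by carbene pathways other than rearrangement; the ketene may dimerise faster than the alkyne captures it; or the cyclobutenone may not open. The fallback generates the same ketene thermally, without light, and sets out from 17. AgO2CPh-catalysed Wolff rearrangement in aqueous THF with Et3N (Arndt–Eistert homologation) should give (R)-2-(5-{4-(methoxymethoxy)-2-[2-(triethylsilyloxy)propan-2-yl]-2,3-dihydrobenzofuran-5-yl}-4-oxo-4H-pyran-2-yl)acetic acid F1, which is kept cold and used at once. 1-Chloro-N,N,2-trimethylprop-1-en-1-amine in CH2Cl2 should convert it, without release of acid, into the corresponding acetyl chloride F2. Slow addition of Et3N to F2 and 22 in toluene at rt should form ketene 23 by dehydrochlorination, where the route is rejoined; warming to 80 °C carries it through 24, 25 and 26 to 27. Cycloaddition of arylketenes made from acid chlorides with alkoxyalkynes, followed by thermal rearrangement to phenols, is established chemistry (Smith–Hoehn-type benzannulation).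

Step 11. What may go wrong: fragmentation of the lithiated isoxazole may be incomplete; the ynolate may add to the benzonitrile formed beside it; silylation may occur on carbon to give a silylketene; or the volatile, moisture-sensitive product may be lost on isolation. The fallback sets out from acetylene and 19. Acetylene in THF at −78 °C is monolithiated with n-BuLi to lithium acetylide F3, which is oxygenated by lithium tert-butyl peroxide F4 (made from t-BuOOH and LiN(SiMe3)2) to the same ynolate 21. Silylation with 19 then rejoins the route at 22. This is the known electrophilic oxygenation of lithium acetylides to ynolates, and it forms no nitrile by-product.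

Step 10. What may go wrong: diazomethane may add as a 1,3-dipole to the acyl-activated C2=C3 bond of the pyranone, or may attack the carbonate carbonyl of the mixed anhydride, giving the methyl ester instead of the diazo ketone. The fallback is a detrifluoroacetylative diazo transfer, which needs no diazomethane and sets out from 14. MnO2 in CH2Cl2 should give the 4-oxo-4H-pyran-2-carbaldehyde F5. MeTi(OiPr)3, which adds to aldehydes in preference to the pyranone carbonyl, should give the 1-hydroxyethyl pyranone F6 as a mixture at the new carbinol carbon. Dess–Martin periodinane should give the 2-acetylpyranone F7. LiN(SiMe3)2 and CF3CO2CH2CF3 in THF at −78 °C should give the trifluoroacetylated diketone F8, which is not isolated, and MsN3, Et3N and water in MeCN should deliver 17, where the route is rejoined.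

Further compounds
F1 | step 12 | (R)-2-(5-{4-(methoxymethoxy)-2-[2-(triethylsilyloxy)propan-2-yl]-2,3-dihydrobenzofuran-5-yl}-4-oxo-4H-pyran-2-yl)acetic acid | CC(C)(O[Si](CC)(CC)CC)[C@H]1Cc2c(ccc(-c3coc(CC(O)=O)cc3=O)c2OCOC)O1
F2 | step 12 | (R)-2-(5-{4-(methoxymethoxy)-2-[2-(triethylsilyloxy)propan-2-yl]-2,3-dihydrobenzofuran-5-yl}-4-oxo-4H-pyran-2-yl)acetyl chloride | CC(C)(O[Si](CC)(CC)CC)[C@H]1Cc2c(ccc(-c3coc(CC(Cl)=O)cc3=O)c2OCOC)O1
F3 | step 11 | lithium acetylide | [Li]C#C
F4 | step 11 | lithium tert-butyl peroxide | CC(C)(C)OO[Li]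
F5 | step 10 | (R)-5-{4-(methoxymethoxy)-2-[2-(triethylsilyloxy)propan-2-yl]-2,3-dihydrobenzofuran-5-yl}-4-oxo-4H-pyran-2-carbaldehyde | CC(C)(O[Si](CC)(CC)CC)[C@H]1Cc2c(ccc(-c3coc(C=O)cc3=O)c2OCOC)O1
F6 | step 10 | 2-(1-hydroxyethyl)-5-{(R)-4-(methoxymethoxy)-2-[2-(triethylsilyloxy)propan-2-yl]-2,3-dihydrobenzofuran-5-yl}-4H-pyran-4-one, both epimers at the carbinol carbon | CC(C)(O[Si](CC)(CC)CC)[C@H]1Cc2c(ccc(-c3coc(C(C)O)cc3=O)c2OCOC)O1
F7 | step 10 | (R)-2-acetyl-5-{4-(methoxymethoxy)-2-[2-(triethylsilyloxy)propan-2-yl]-2,3-dihydrobenzofuran-5-yl}-4H-pyran-4-one | CC(C)(O[Si](CC)(CC)CC)[C@H]1Cc2c(ccc(-c3coc(C(C)=O)cc3=O)c2OCOC)O1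
F8 | step 10 | (R)-4,4,4-trifluoro-1-(5-{4-(methoxymethoxy)-2-[2-(triethylsilyloxy)propan-2-yl]-2,3-dihydrobenzofuran-5-yl}-4-oxo-4H-pyran-2-yl)butane-1,3-dione | CC(C)(O[Si](CC)(CC)CC)[C@H]1Cc2c(ccc(-c3coc(C(=O)CC(=O)C(F)(F)F)cc3=O)c2OCOC)O1
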